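## The problem

Pollenitin 8-acetate (24) is a flavonol: a 4H-chromen-4-one (rings A and C) with a 4-hydroxyphenyl group (ring B) on C2 and a hydroxyl on C3. The skeleton is simple, and the difficulty lies in ring A. There C5, C7, C8 and C8a carry four oxygens in a 1,2,3,5 arrangement, each in a different state (chelated phenol, methyl ether, acetate, ring oxygen O1), so each must be addressable on its own. The target has no stereocentre. C2 and C3 are stereogenic only in saturated precursors, both are erased when ring C reaches the pyranone level, and neither needs control. The aryl acetate on C8 is the fragile group. It will not survive alkoxide, hydride or organometallic reagents, so it must be introduced late on the only free hydroxyl then present, and the hydroxyls on C3, C5 and C4' must afterwards be freed under neutral conditions. The feature that makes the key step possible is that C3 and C4 of ring C are neighbours and both at the carbonyl oxidation level, the flavonol being the enol of a chromane-3,4-dione. Two aldehyde carbons held together by the O1–C2 ether can therefore be joined to C3–C4, closing ring C, if a carbene catalyst makes one of them nucleophilic.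

## Retrosynthesis

**24 back to 20 (protecting-group logic).** The last cut removes the three benzyl groups on O3, O5 and O4' of 23 by hydrogenolysis, the one deprotection that leaves an aryl acetate untouched. The acetate is cut next, which leads to 22 with a single free hydroxyl on C8. That hydroxyl must have carried a group orthogonal to benzyl, and an allyl ether (21) is chosen because it is removed by a palladium catalyst under neutral conditions. The benzyl group on O3 of 21 is cut to give flavonol 20. It is needed because the 3-hydroxyl would otherwise compete with the 8-hydroxyl for the acetyl group. These four operations ask only for standard reactions on a stable aromatic pyranone.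

**20 back to 18 (oxidation level).** Flavonol 20 is the enol of dione 19, which arises from ketol 18 by oxidation of the C3 carbinol. Cutting here rather than keeping ring C aromatic up to ring closure means that ring C can be formed at the saturated level. Two stereocentres appear in 18, but both vanish again in 20, so the forward step only has to oxidise a secondary alcohol next to a ketone.

**18 back to 17 (key disconnection, C3–C4).** Cutting C3–C4 of ketol 18 gives dialdehyde 17, in which the ring A aldehyde (future C4) and an aliphatic aldehyde (future C3) are tethered through O1–C2. Against the classical cuts at O1–C2 or C4–C4a this cut has the C3 oxygen in place from the start and requires no acetophenone or chalcone of ring A. The precursor is much simpler than 18: an aryl ether with two formyl groups and no ring C. The forward reaction must turn the ring A aldehyde, not the aliphatic one, into the acyl anion equivalent, and close a six-membered ring.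

**17 back to 10 and 14 (O1–C2 and redox adjustment).** The aliphatic aldehyde of 17 cannot be carried far, so 17 is traced to diol 16 and this to aldehyde ester 15. The ester cannot be half-reduced beside a free aryl aldehyde, so both carbonyls are reduced and both alcohols re-oxidised. Cutting O1–C2 of 15 gives salicylaldehyde 10 and α-bromo ester 14. This is an SN2 etherification with a highly reactive secondary benzylic α-halo ester, chosen over a Mitsunobu or carbenoid insertion because both partners are then made in one step each from simple precursors. Bromo ester 14 comes from commercial arylacetate 11 by polar α-bromination through enolate 12 and silyl ketene acetal 13. A radical bromination is avoided because the benzylic ether methylene would compete.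

**10 back to 8 (C4a–CHO).** The formyl group of 10 is cut to give phenol 8. In 8 the hydroxyl that will become O1 has one substituted ortho position (the allyloxy group) and one free ortho position, so a magnesium-directed ortho-formylation can react at only one site, which is the future C4a. Freeing this hydroxyl later by Lewis acid demethylation of an ortho-methoxy aldehyde was rejected, because the benzyl ether on the other ortho position would be cleaved first.

**8 back to 1 (ring A oxygens).** Phenol 8 is traced through aryl bromide 5, phenol 4 (formed via formate 3) and allyl ether 2 to 5-bromovanillin (1). In 1 every ring A oxygen is already marked differently: the phenol becomes the allyl-protected O8, the methyl ether is the 7-methoxy group, the formyl carbon is exchanged for the O5 oxygen by Baeyer–Villiger oxidation, and the bromine is exchanged for the future O1 through aryllithium 6 and borate 7. At no point do two like groups have to be told apart, which is the advantage over symmetric dimethoxyhydroquinone-type precursors.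

## Roads not taken

**Alternative 1:** The cut is O1–C8a. A 1,3-diketone carrying a quinone, 2-(benzyloxy)-1-[4-(benzyloxy)phenyl]-3-(4-methoxy-3,6-dioxocyclohexa-1,4-dien-1-yl)propane-1,3-dione A1, would be released by oxidative demethylation of its hydroquinone dimethyl ether. The enol oxygen then adds to the quinone carbon next to the acyl group, and tautomerisation gives 3-(benzyloxy)-2-[4-(benzyloxy)phenyl]-5,8-dihydroxy-7-methoxy-4H-chromen-4-one A2.
- Merits: A2 has the C8 hydroxyl free and the C5 hydroxyl tied up in the hydrogen bond to C4=O, so acetylation and hydrogenolysis would finish the synthesis in two steps with no allyl group. The quinone carbon attacked is the most electrophilic one.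
- Weak points: A1 is an acylquinone, prone to hydration, conjugate addition of any nucleophile and self-condensation. The oxidant that forms it must spare an electron-rich benzyloxyaryl ketone and an enolised diketone that is itself oxidisable at its central carbon. The final acetylation relies on a reactivity difference between two free phenols rather than on protection.
- Comparison: in step count after ring closure this road is better. The chosen plan sets against it that every ring A oxygen stays in a defined protected form, that the acetate goes onto a single free hydroxyl, and that no quinone is generated beside benzyl-protected electron-rich rings.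

**Alternative 2:** The cuts are C4a–C4, C4–C3 and O1–C2. 3-(Benzyloxy)-2-iodo-5-methoxy-6-(methoxymethoxy)phenol A3, 1-(benzyloxy)-4-ethynylbenzene A4 and carbon monoxide A5 would be combined under PdCl2(PPh3)2 (divalent palladium, reduced in the flask to zerovalent palladium) in a secondary amine, giving 5-(benzyloxy)-2-[4-(benzyloxy)phenyl]-7-methoxy-8-(methoxymethoxy)-4H-chromen-4-one A6.
- Merits: it is the most convergent road, forming three bonds and ring C in one step from two simple pieces, and the reaction class is well established for flavones.
- Weak points: A6 has hydrogen on C3, so the 3-hydroxyl must be introduced afterwards by a C–H oxidation on a crowded, electron-rich flavone. The iodide of A3 is flanked on both sides, which slows oxidative addition and gives the competing five-membered (5-exo) closure more room. A3 itself requires a regioselective iodination.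
- Comparison: for the ring-forming event itself this road is probably more reliable than the benzoin closure. The chosen plan sets against it that the C3 oxygen is built in by the bond-forming step, so no late oxidation of the heterocycle is needed.

**Alternative 3:** The cut is C4–C4a. (E)-3-[2-(Allyloxy)-5-(benzyloxy)-3-methoxyphenoxy]-2-(benzyloxy)-3-[4-(benzyloxy)phenyl]acrylic acid A7 would be activated as a mixed anhydride and the acyl group would attack the ring A carbon ortho to the ether oxygen. The product, 8-(allyloxy)-3,5-bis(benzyloxy)-2-[4-(benzyloxy)phenyl]-7-methoxy-4H-chromen-4-one A8, is the same compound as 21.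
- Merits: the carbon attacked is activated by three oxygens and is the only one within reach. No formyl group is needed on ring A, and phenol 8 could serve as the ring A building block. A8 is already at the flavonol level with O3 protected, so the oxidation and benzylation of steps 11 and 12 would be saved.
- Weak points: A7 is a tetrasubstituted enol ether acid in which the carboxyl group must be cis to the aryloxy group, and no short, geometry-defined access to it from 8 is apparent. The strongly acidic activation also threatens the benzyl and allyl ethers on a very electron-rich ring.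
- Comparison: if A7 were at hand this road would be shorter. The chosen plan sets against it a cyclisation precursor assembled by a simple SN2 etherification and functional-group changes, with no alkene geometry to control.

Key step: step 10

Assumption: compounds 14–19 are racemic (18 is drawn as one enantiomer of the trans pair). Since 24 has no stereocentre, no enantiocontrol is attempted. Compounds 1 and 11 are taken as commercially available.

## Steps

Step 1
Reactants: 1 3-bromo-4-hydroxy-5-methoxybenzaldehyde (5-bromovanillin)
Product: 2 4-(allyloxy)-3-bromo-5-methoxybenzaldehyde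
Conditions: allyl bromide, K2CO3, DMF, 50 °C
Reagents that add atoms: allyl bromide, C=CCBr
Why: Williamson ether synthesis; the phenoxide para to the formyl group forms readily with carbonate and is O-alkylated by the unhindered allylic bromide.

Step 2
Reactants: 2 4-(allyloxy)-3-bromo-5-methoxybenzaldehyde
Product: 4 4-(allyloxy)-3-bromo-5-methoxyphenol, via aryl formate 3 (not isolated)
Conditions: mCPBA, CH2Cl2, 0 to 23 °C; then K2CO3 (cat.), MeOH, 23 °C
Reagents that add atoms: 3-chloroperoxybenzoic acid (mCPBA), O=C(OO)c1cccc(Cl)c1
Why: Baeyer–Villiger (Dakin-type) oxidation of an alkoxybenzaldehyde with aryl migration to oxygen, followed by methanolysis of the formate; the monosubstituted, inductively deactivated allyl ether alkene should be epoxidised far more slowly than the aldehyde is consumed.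

Step 3
Reactants: 4 4-(allyloxy)-3-bromo-5-methoxyphenol
Product: 5 2-(allyloxy)-5-(benzyloxy)-1-bromo-3-methoxybenzene
Conditions: benzyl bromide, K2CO3, DMF, 23 °C
Reagents that add atoms: benzyl bromide, BrCc1ccccc1
Why: Williamson ether synthesis on an unhindered phenol flanked by two ring hydrogens; it fixes the future O5 as the benzyl ether.

Step 4
Reactants: 5 2-(allyloxy)-5-(benzyloxy)-1-bromo-3-methoxybenzene
Product: 8 2-(allyloxy)-5-(benzyloxy)-3-methoxyphenol, via aryllithium 6 (not isolated), via lithium aryltrimethoxyborate 7 (not isolated)
Conditions: n-BuLi, THF, −78 °C; B(OMe)3, −78 to 0 °C; then AcOH, 30% H2O2, 0 to 23 °C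
Reagents that add atoms: hydrogen peroxide, OO
Why: Bromine–lithium exchange, borylation and oxidative 1,2-aryl shift from boron to oxygen, the standard conversion of an aryl bromide into a phenol; at −78 °C exchange is much faster than deprotonation or carbolithiation of the allyl and benzyl ethers.

Step 5
Reactants: 8 2-(allyloxy)-5-(benzyloxy)-3-methoxyphenol
Product: 10 3-(allyloxy)-6-(benzyloxy)-2-hydroxy-4-methoxybenzaldehyde, via hydroxymethylphenol magnesium salt 9 (not isolated)
Conditions: MgCl2, Et3N, (CH2O)n, MeCN, reflux
Reagents that add atoms: paraformaldehyde (formaldehyde source), C=O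
Why: Magnesium-mediated ortho-formylation of a phenol (Casnati–Skattebøl): formaldehyde is delivered within the magnesium phenoxide to the ortho carbon and the hydroxymethyl group is oxidised by hydride transfer to a second formaldehyde. Only one ortho position of 8 is free, so the regiochemistry is fixed and the para position is not touched.

Step 6
Reactants: 11 methyl 2-[4-(benzyloxy)phenyl]acetate
Product: 14 methyl 2-bromo-2-[4-(benzyloxy)phenyl]acetate (racemic), via lithium enolate 12 (not isolated), via silyl ketene acetal 13 (not isolated)
Conditions: LiN(SiMe3)2, THF, −78 °C; Me3SiCl; then NBS, −78 to 0 °C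
Reagents that add atoms: N-bromosuccinimide, O=C1CCC(=O)N1Br
Why: Polar α-bromination of an ester through its silyl ketene acetal; the ionic path avoids the radical bromination of the benzyl ether methylene, and trapping as the silyl ketene acetal suppresses double bromination and enolate coupling.

Step 7
Reactants: 10 3-(allyloxy)-6-(benzyloxy)-2-hydroxy-4-methoxybenzaldehyde; 14 methyl 2-bromo-2-[4-(benzyloxy)phenyl]acetate
Product: 15 methyl 2-[2-(allyloxy)-5-(benzyloxy)-6-formyl-3-methoxyphenoxy]-2-[4-(benzyloxy)phenyl]acetate (racemic)
Conditions: K2CO3, DMF, 23 °C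
Reagents that add atoms: none
Why: SN2 O-alkylation (Williamson) of the phenoxide by a secondary benzylic α-bromo ester, an electrophile reactive enough for a doubly flanked phenoxide at room temperature. The ring A aldehyde is deactivated by three ortho/para alkoxy donors, so aldol addition of the product's α-carbon to it should be reversible and unfavourable under these mild conditions.

Step 8
Reactants: 15 methyl 2-[2-(allyloxy)-5-(benzyloxy)-6-formyl-3-methoxyphenoxy]-2-[4-(benzyloxy)phenyl]acetate
Product: 16 2-[2-(allyloxy)-5-(benzyloxy)-6-(hydroxymethyl)-3-methoxyphenoxy]-2-[4-(benzyloxy)phenyl]ethan-1-ol (racemic)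
Conditions: LiAlH4, THF, 0 °C
Reagents that add atoms: none
Why: Hydride reduction of ester and aldehyde to the two primary alcohols; aryl, benzyl and allyl ethers are inert, and the reduction removes the need to differentiate the two carbonyl groups.

Step 9
Reactants: 16 2-[2-(allyloxy)-5-(benzyloxy)-6-(hydroxymethyl)-3-methoxyphenoxy]-2-[4-(benzyloxy)phenyl]ethan-1-ol
Product: 17 2-[2-(allyloxy)-5-(benzyloxy)-6-formyl-3-methoxyphenoxy]-2-[4-(benzyloxy)phenyl]acetaldehyde (racemic)
Conditions: Dess–Martin periodinane, CH2Cl2, 0 to 23 °C; filtered through a short silica pad and used at once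
Reagents that add atoms: none
Why: Dess–Martin oxidation of both primary alcohols to aldehydes under base-free conditions, which spares the easily enolised α-aryl-α-aryloxy aldehyde; over-oxidation to acids does not occur with this reagent.

Step 10
Reactants: 17 2-[2-(allyloxy)-5-(benzyloxy)-6-formyl-3-methoxyphenoxy]-2-[4-(benzyloxy)phenyl]acetaldehyde
Product: 18 rac-(2R,3R)-8-(allyloxy)-5-(benzyloxy)-2-[4-(benzyloxy)phenyl]-3-hydroxy-7-methoxychroman-4-one (2,3-trans)
Conditions: 2-(pentafluorophenyl)-6,7-dihydro-5H-pyrrolo[2,1-c][1,2,4]triazol-2-ium tetrafluoroborate (20 mol %), Et3N (20 mol %), THF, 23 °C, Ar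
Reagents that add atoms: none
Why: Intramolecular crossed benzoin reaction under N-heterocyclic carbene catalysis, the reaction type that closes C3–C4 of chroman-4-ones from salicylaldehyde ethers carrying a carbonyl acceptor on the ether carbon. The triazolylidene adds to the ring A aldehyde, proton transfer gives the enaminol (Breslow intermediate), its carbon (the future C4) adds to the aliphatic aldehyde (C3), and collapse of the adduct releases the carbene and the C4 ketone. Ring C closes in the 6-exo-trig mode. The new C3 stereocentre is set relative to the existing racemic C2 under thermodynamic control: the benzoin addition is reversible and C3 epimerises by enolisation, so the 2,3-trans ketol with aryl and hydroxyl both equatorial should dominate, and since both centres are erased in step 11 the ratio is not critical. The selectivity the step does need is for ring A as the acyl anion donor, because an enaminol formed at the aliphatic aldehyde has the ring A aryloxide on the adjacent carbon and would expel it. The electron-poor N-pentafluorophenyl carbene is chosen because it adds to aldehydes reversibly and belongs to the catalyst class of benzoin and Stetter chemistry rather than of redox reactions that expel leaving groups. The branched, crowded α-carbon disfavours carbene attack at the aliphatic aldehyde, and the substoichiometric weak base limits its enolisation. Once ring A carries the carbene, closure onto the more electrophilic aliphatic carbonyl is fast, and the ketol with the carbonyl conjugated to ring A is the more stable regioisomer.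

Step 11
Reactants: 18 rac-(2R,3R)-8-(allyloxy)-5-(benzyloxy)-2-[4-(benzyloxy)phenyl]-3-hydroxy-7-methoxychroman-4-one
Product: 20 8-(allyloxy)-5-(benzyloxy)-2-[4-(benzyloxy)phenyl]-3-hydroxy-7-methoxy-4H-chromen-4-one, via chromane-3,4-dione 19 (not isolated)
Conditions: (COCl)2, DMSO, CH2Cl2, −78 °C; Et3N, −78 to 0 °C
Reagents that add atoms: none
Why: Swern oxidation of an α-hydroxy ketone to the 1,2-dione, which enolises at once towards C2 to the aromatic 3-hydroxypyranone; the activated sulfoxide is destroyed by the amine before the enol appears, and any regioisomeric or cis ketol is oxidised to the same dione.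

Step 12
Reactants: 20 8-(allyloxy)-5-(benzyloxy)-2-[4-(benzyloxy)phenyl]-3-hydroxy-7-methoxy-4H-chromen-4-one
Product: 21 8-(allyloxy)-3,5-bis(benzyloxy)-2-[4-(benzyloxy)phenyl]-7-methoxy-4H-chromen-4-one
Conditions: benzyl bromide, K2CO3, DMF, 60 °C
Reagents that add atoms: benzyl bromide, BrCc1ccccc1
Why: Williamson O-alkylation of the acidic 3-hydroxyl, the only free hydroxyl in 20; protecting it prevents competition with the 8-hydroxyl in step 14.

Step 13
Reactants: 21 8-(allyloxy)-3,5-bis(benzyloxy)-2-[4-(benzyloxy)phenyl]-7-methoxy-4H-chromen-4-one
Product: 22 3,5-bis(benzyloxy)-2-[4-(benzyloxy)phenyl]-8-hydroxy-7-methoxy-4H-chromen-4-one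
Conditions: Pd(PPh3)4 (5 mol %, zerovalent palladium), morpholine, THF, 23 °C
Reagents that add atoms: none
Why: Palladium-catalysed deallylation (Tsuji–Trost type): ionisation of the aryl allyl ether to an allylpalladium complex and capture of the allyl group by morpholine; benzyl ethers and the pyranone are unaffected.

Step 14
Reactants: 22 3,5-bis(benzyloxy)-2-[4-(benzyloxy)phenyl]-8-hydroxy-7-methoxy-4H-chromen-4-one
Product: 23 3,5-bis(benzyloxy)-2-[4-(benzyloxy)phenyl]-7-methoxy-4-oxo-4H-chromen-8-yl acetate
Conditions: Ac2O, pyridine, DMAP (cat.), CH2Cl2, 23 °C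
Reagents that add atoms: acetic anhydride, CC(=O)OC(C)=O
Why: Nucleophile-catalysed O-acetylation of a phenol; the 8-hydroxyl is the only free hydroxyl, so no selectivity is required.

Step 15
Reactants: 23 3,5-bis(benzyloxy)-2-[4-(benzyloxy)phenyl]-7-methoxy-4-oxo-4H-chromen-8-yl acetate
Product: 24 3,5-dihydroxy-2-(4-hydroxyphenyl)-7-methoxy-4-oxo-4H-chromen-8-yl acetate (pollenitin 8-acetate)
Conditions: H2 (1 atm), 10% Pd/C, EtOAc–THF, 23 °C
Reagents that add atoms: none
Why: Hydrogenolysis of the three benzyl ethers under neutral, non-nucleophilic conditions; the aryl acetate and the pyranone double bond should be retained, and no free hydroxyl is adjacent to the acetate, so acyl migration is not expected.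

## Compound list

1 | 3-bromo-4-hydroxy-5-methoxybenzaldehyde (5-bromovanillin) | COc1cc(C=O)cc(Br)c1O | starting material
2 | 4-(allyloxy)-3-bromo-5-methoxybenzaldehyde | COc1cc(C=O)cc(Br)c1OCC=C | intermediate
3 | 4-(allyloxy)-3-bromo-5-methoxyphenyl formate | COc1cc(OC=O)cc(Br)c1OCC=C | intermediate (not isolated)
4 | 4-(allyloxy)-3-bromo-5-methoxyphenol | COc1cc(O)cc(Br)c1OCC=C | intermediate
5 | 2-(allyloxy)-5-(benzyloxy)-1-bromo-3-methoxybenzene | COc1cc(OCc2ccccc2)cc(Br)c1OCC=C | intermediate
6 | [2-(allyloxy)-5-(benzyloxy)-3-methoxyphenyl]lithium | [Li]c1cc(OCc2ccccc2)cc(OC)c1OCC=C | intermediate (not isolated)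
7 | lithium [2-(allyloxy)-5-(benzyloxy)-3-methoxyphenyl]trimethoxyborate | [Li+].CO[B-](OC)(OC)c1cc(OCc2ccccc2)cc(OC)c1OCC=C | intermediate (not isolated)
8 | 2-(allyloxy)-5-(benzyloxy)-3-methoxyphenol | COc1cc(OCc2ccccc2)cc(O)c1OCC=C | intermediate
9 | 2-(allyloxy)-5-(benzyloxy)-6-(hydroxymethyl)-3-methoxyphenol (present as its magnesium phenoxide) | COc1cc(OCc2ccccc2)c(CO)c(O)c1OCC=C | intermediate (not isolated)
10 | 3-(allyloxy)-6-(benzyloxy)-2-hydroxy-4-methoxybenzaldehyde | COc1cc(OCc2ccccc2)c(C=O)c(O)c1OCC=C | intermediate
11 | methyl 2-[4-(benzyloxy)phenyl]acetate | COC(=O)Cc1ccc(OCc2ccccc2)cc1 | starting material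
12 | lithium 2-[4-(benzyloxy)phenyl]-1-methoxyethen-1-olate (lithium enolate of 11) | [Li+].COC([O-])=Cc1ccc(OCc2ccccc2)cc1 | intermediate (not isolated)
13 | {[2-[4-(benzyloxy)phenyl]-1-methoxyethenyl]oxy}trimethylsilane (silyl ketene acetal, alkene geometry not defined) | COC(O[Si](C)(C)C)=Cc1ccc(OCc2ccccc2)cc1 | intermediate (not isolated)
14 | methyl 2-bromo-2-[4-(benzyloxy)phenyl]acetate (racemic) | COC(=O)C(Br)c1ccc(OCc2ccccc2)cc1 | intermediate
15 | methyl 2-[2-(allyloxy)-5-(benzyloxy)-6-formyl-3-methoxyphenoxy]-2-[4-(benzyloxy)phenyl]acetate (racemic) | COC(=O)C(Oc1c(OCC=C)c(OC)cc(OCc2ccccc2)c1C=O)c1ccc(OCc2ccccc2)cc1 | intermediate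
16 | 2-[2-(allyloxy)-5-(benzyloxy)-6-(hydroxymethyl)-3-methoxyphenoxy]-2-[4-(benzyloxy)phenyl]ethan-1-ol (racemic) | OCC(Oc1c(OCC=C)c(OC)cc(OCc2ccccc2)c1CO)c1ccc(OCc2ccccc2)cc1 | intermediate
17 | 2-[2-(allyloxy)-5-(benzyloxy)-6-formyl-3-methoxyphenoxy]-2-[4-(benzyloxy)phenyl]acetaldehyde (racemic) | O=CC(Oc1c(OCC=C)c(OC)cc(OCc2ccccc2)c1C=O)c1ccc(OCc2ccccc2)cc1 | intermediate
18 | rac-(2R,3R)-8-(allyloxy)-5-(benzyloxy)-2-[4-(benzyloxy)phenyl]-3-hydroxy-7-methoxychroman-4-one (2,3-trans, one enantiomer drawn) | O=C1c2c(OCc3ccccc3)cc(OC)c(OCC=C)c2O[C@H](c2ccc(OCc3ccccc3)cc2)[C@H]1O | intermediate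
19 | 8-(allyloxy)-5-(benzyloxy)-2-[4-(benzyloxy)phenyl]-7-methoxychromane-3,4-dione (racemic) | O=C1C(=O)c2c(OCc3ccccc3)cc(OC)c(OCC=C)c2OC1c1ccc(OCc2ccccc2)cc1 | intermediate (not isolated)
20 | 8-(allyloxy)-5-(benzyloxy)-2-[4-(benzyloxy)phenyl]-3-hydroxy-7-methoxy-4H-chromen-4-one | COc1cc(OCc2ccccc2)c2c(=O)c(O)c(-c3ccc(OCc4ccccc4)cc3)oc2c1OCC=C | intermediate
21 | 8-(allyloxy)-3,5-bis(benzyloxy)-2-[4-(benzyloxy)phenyl]-7-methoxy-4H-chromen-4-one | COc1cc(OCc2ccccc2)c2c(=O)c(OCc3ccccc3)c(-c3ccc(OCc4ccccc4)cc3)oc2c1OCC=C | intermediate
22 | 3,5-bis(benzyloxy)-2-[4-(benzyloxy)phenyl]-8-hydroxy-7-methoxy-4H-chromen-4-one | COc1cc(OCc2ccccc2)c2c(=O)c(OCc3ccccc3)c(-c3ccc(OCc4ccccc4)cc3)oc2c1O | intermediate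
23 | 3,5-bis(benzyloxy)-2-[4-(benzyloxy)phenyl]-7-methoxy-4-oxo-4H-chromen-8-yl acetate | COc1cc(OCc2ccccc2)c2c(=O)c(OCc3ccccc3)c(-c3ccc(OCc4ccccc4)cc3)oc2c1OC(C)=O | intermediate
24 | 3,5-dihydroxy-2-(4-hydroxyphenyl)-7-methoxy-4-oxo-4H-chromen-8-yl acetate (pollenitin 8-acetate) | COc1cc(O)c2c(=O)c(O)c(-c3ccc(O)cc3)oc2c1OC(C)=O | target

## Step count and least certain steps

Total: 15 steps. Longest linear sequence: 14 steps (1 to 24 through steps 1–5 and 7–15); step 6 is a one-step side branch.

**Step 10 (key step).** The most likely failure is that the catalyst engages the wrong aldehyde. The carbene may add to the more electrophilic aliphatic aldehyde rather than the crowded, electron-rich ring A aldehyde. The enaminol formed there would expel the ring A aryloxide from C2, the internal redox path known for α-aryloxy aldehydes, which severs the O1–C2 tether instead of closing ring C. Base-induced enolisation of the same aldehyde followed by aldol addition to the ring A formyl group is a second drain. The fallback sets out from 10, returns at 21 and replaces steps 7–12; ring C is then closed at O1–C2 by the Baker–Venkataraman sequence. Benzyloxymethyllithium (from Bu3SnCH2OBn and n-BuLi, THF, −78 °C, in excess to allow for the phenoxide) is added to 10 to give 1-[3-(allyloxy)-6-(benzyloxy)-2-hydroxy-4-methoxyphenyl]-2-(benzyloxy)ethan-1-ol F1. Oxidation of the benzylic carbinol (MnO2, CH2Cl2) gives 1-[3-(allyloxy)-6-(benzyloxy)-2-hydroxy-4-methoxyphenyl]-2-(benzyloxy)ethan-1-one F2. O-Aroylation with 4-(benzyloxy)benzoyl chloride in pyridine gives 2-(allyloxy)-5-(benzyloxy)-6-[2-(benzyloxy)acetyl]-3-methoxyphenyl 4-(benzyloxy)benzoate F3. KOH in pyridine at 50 °C then induces the acyl shift to 1-[3-(allyloxy)-6-(benzyloxy)-2-hydroxy-4-methoxyphenyl]-2-(benzyloxy)-3-[4-(benzyloxy)phenyl]propane-1,3-dione F4. Cyclodehydration (NaOAc, AcOH, 100 °C) closes the pyranone to 21, from which steps 13–15 follow unchanged.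

**Step 9.** The aliphatic aldehyde may be lost while it is generated and handled, through enolisation at the doubly activated C2–H, hydration, autoxidation, or intramolecular aldol addition. Incomplete oxidation of the hindered benzylic alcohol is also possible. The fallback sets out from 15 and returns at 17, so that 17 is reached by unmasking rather than by oxidation. The ring A aldehyde of 15 is converted into its dimethyl acetal (HC(OMe)3, MeOH, cat. TsOH) to give methyl 2-[2-(allyloxy)-5-(benzyloxy)-6-(dimethoxymethyl)-3-methoxyphenoxy]-2-[4-(benzyloxy)phenyl]acetate F5. The ester is half-reduced with i-Bu2AlH in toluene at −78 °C, the α-aryloxy group stabilising the tetrahedral aluminate, to give 2-[2-(allyloxy)-5-(benzyloxy)-6-(dimethoxymethyl)-3-methoxyphenoxy]-2-[4-(benzyloxy)phenyl]acetaldehyde F6. Brief treatment with pyridinium 4-toluenesulfonate in aqueous acetone cleaves the very labile acetal of the electron-rich aldehyde and delivers 17 directly before step 10.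

**Step 7.** O-Alkylation of the hydrogen-bonded phenoxide, flanked on both sides, may be slow. That would give time for addition of the product's acidic α-C–H to the neighbouring formyl group, or for consumption of 14 by hydrolysis and self-condensation. The fallback sets out from 10, with the partner made from 11, and returns at 15. Hydroxylation of the potassium enolate of 11 (KN(SiMe3)2; 2-(phenylsulfonyl)-3-phenyloxaziridine, THF, −78 °C) gives methyl 2-[4-(benzyloxy)phenyl]-2-hydroxyacetate F7. Mitsunobu etherification of 10, an acidic phenol, with F7 (PPh3, diisopropyl azodicarboxylate, toluene, 0 to 23 °C) then forms the O1–C2 bond without base and gives 15.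

**Step 11.** Oxidation of the hindered carbinol may be incomplete, the activated sulfoxide may attack the electron-rich ring A or the enol oxygen, or the dione may undergo base-induced ring contraction before it enolises. The fallback sets out from 18, returns at 21 and replaces steps 11 and 12. Acid-catalysed O-benzylation of the carbinol (benzyl 2,2,2-trichloroacetimidate, cat. CF3SO3H, CH2Cl2) gives rac-(2R,3R)-8-(allyloxy)-3,5-bis(benzyloxy)-2-[4-(benzyloxy)phenyl]-7-methoxychroman-4-one F8. Dehydrogenation across C2–C3 with DDQ in dioxane at reflux then gives 21.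

## Further compounds

F1 | step 10 | 1-[3-(allyloxy)-6-(benzyloxy)-2-hydroxy-4-methoxyphenyl]-2-(benzyloxy)ethan-1-ol (racemic) | COc1cc(OCc2ccccc2)c(C(O)COCc2ccccc2)c(O)c1OCC=C
F2 | step 10 | 1-[3-(allyloxy)-6-(benzyloxy)-2-hydroxy-4-methoxyphenyl]-2-(benzyloxy)ethan-1-one | COc1cc(OCc2ccccc2)c(C(=O)COCc2ccccc2)c(O)c1OCC=C
F3 | step 10 | 2-(allyloxy)-5-(benzyloxy)-6-[2-(benzyloxy)acetyl]-3-methoxyphenyl 4-(benzyloxy)benzoate | COc1cc(OCc2ccccc2)c(C(=O)COCc2ccccc2)c(OC(=O)c2ccc(OCc3ccccc3)cc2)c1OCC=C
F4 | step 10 | 1-[3-(allyloxy)-6-(benzyloxy)-2-hydroxy-4-methoxyphenyl]-2-(benzyloxy)-3-[4-(benzyloxy)phenyl]propane-1,3-dione (racemic) | COc1cc(OCc2ccccc2)c(C(=O)C(OCc2ccccc2)C(=O)c2ccc(OCc3ccccc3)cc2)c(O)c1OCC=C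
F5 | step 9 | methyl 2-[2-(allyloxy)-5-(benzyloxy)-6-(dimethoxymethyl)-3-methoxyphenoxy]-2-[4-(benzyloxy)phenyl]acetate (racemic) | COC(=O)C(Oc1c(OCC=C)c(OC)cc(OCc2ccccc2)c1C(OC)OC)c1ccc(OCc2ccccc2)cc1
F6 | step 9 | 2-[2-(allyloxy)-5-(benzyloxy)-6-(dimethoxymethyl)-3-methoxyphenoxy]-2-[4-(benzyloxy)phenyl]acetaldehyde (racemic) | O=CC(Oc1c(OCC=C)c(OC)cc(OCc2ccccc2)c1C(OC)OC)c1ccc(OCc2ccccc2)cc1
F7 | step 7 | methyl 2-[4-(benzyloxy)phenyl]-2-hydroxyacetate (racemic) | COC(=O)C(O)c1ccc(OCc2ccccc2)cc1
F8 | step 11 | rac-(2R,3R)-8-(allyloxy)-3,5-bis(benzyloxy)-2-[4-(benzyloxy)phenyl]-7-methoxychroman-4-one | O=C1c2c(OCc3ccccc3)cc(OC)c(OCC=C)c2O[C@H](c2ccc(OCc3ccccc3)cc2)[C@H]1OCc1ccccc1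
A1 | alternative 1 | 2-(benzyloxy)-1-[4-(benzyloxy)phenyl]-3-(4-methoxy-3,6-dioxocyclohexa-1,4-dien-1-yl)propane-1,3-dione | COC1=CC(=O)C(=CC1=O)C(=O)C(OCc1ccccc1)C(=O)c1ccc(OCc2ccccc2)cc1
A2 | alternative 1 | 3-(benzyloxy)-2-[4-(benzyloxy)phenyl]-5,8-dihydroxy-7-methoxy-4H-chromen-4-one | COc1cc(O)c2c(=O)c(OCc3ccccc3)c(-c3ccc(OCc4ccccc4)cc3)oc2c1O
A3 | alternative 2 | 3-(benzyloxy)-2-iodo-5-methoxy-6-(methoxymethoxy)phenol | COCOc1c(OC)cc(OCc2ccccc2)c(I)c1O
A4 | alternative 2 | 1-(benzyloxy)-4-ethynylbenzene | C#Cc1ccc(OCc2ccccc2)cc1
A5 | alternative 2 | carbon monoxide | [C-]#[O+]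
A6 | alternative 2 | 5-(benzyloxy)-2-[4-(benzyloxy)phenyl]-7-methoxy-8-(methoxymethoxy)-4H-chromen-4-one | COCOc1c(OC)cc(OCc2ccccc2)c2c(=O)cc(-c3ccc(OCc4ccccc4)cc3)oc12
A7 | alternative 3 | (E)-3-[2-(allyloxy)-5-(benzyloxy)-3-methoxyphenoxy]-2-(benzyloxy)-3-[4-(benzyloxy)phenyl]acrylic acid | OC(=O)/C(OCc1ccccc1)=C(\Oc1cc(OCc2ccccc2)cc(OC)c1OCC=C)c1ccc(OCc2ccccc2)cc1
A8 | alternative 3 | 8-(allyloxy)-3,5-bis(benzyloxy)-2-[4-(benzyloxy)phenyl]-7-methoxy-4H-chromen-4-one (identical with 21) | COc1cc(OCc2ccccc2)c2c(=O)c(OCc3ccccc3)c(-c3ccc(OCc4ccccc4)cc3)oc2c1OCC=C
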